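**Retrosynthetic overview**

- The target, a (2S)-flavanone, is reached from its bis(methoxymethyl) ether by acid-catalysed acetal cleavage; all three prenyl groups are in place before the two aromatic pieces are joined.
- Ring C (O1–C2–C3–C4–C4a–C8a) is disconnected at C4–C4a and O1–C8a: the O1–C2–C3–C4(=O) segment is the four-membered ring of an (S)-4-aryloxetan-2-one and ring A is a 2-fluoroaryllithium, so ring C arises by a 4 → 6 ring expansion in which C4a–C8a is inserted into the acyl–oxygen bond of the lactone.
- Enabling feature: in ring C, O1 and the C4 carbonyl are 1,3-related across C2–C3 (a β-oxy ketone, i.e. an opened β-lactone) and sit ortho to each other on ring A (C8a and C4a), so the ketone formed at C4 activates C8a–F for closure; the C2–O1 bond is never broken and the lactone stereocenter becomes C2.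
- The lactone (ring B piece) comes from 3'-bromo-4'-hydroxyacetophenone by protection, Stille prenylation, Claisen condensation, asymmetric transfer hydrogenation, saponification and lactonisation; the ring A piece comes from 4-bromo-3-fluorophenol by diiodination, protection and twofold Stille prenylation.
- Order of ring formation: rings A and B are bought as benzenes, the oxetanone ring is closed first (step 9) and ring C is formed last from it (step 10).

Key step: step 10

Remark: the sense of induction in step 7 is assigned by analogy with the transfer hydrogenation of aryl alkyl ketones; if the carbinol proved to be (R), the (R,R)-configured catalyst would be used.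

**Route**

Step 1
Reactants: 1 4-bromo-3-fluorophenol
Product: 2 4-bromo-3-fluoro-2,6-diiodophenol
Conditions: NIS (2.1 equiv), p-TsOH·H2O (10 mol%), MeCN, 0 °C to rt
Reagents that add atoms: N-iodosuccinimide, O=C1CCC(=O)N1I
Why: Electrophilic aromatic iodination, in which the hydroxyl group directs to its two free ortho positions because the para position is blocked by bromine.

Step 2
Reactants: 2 4-bromo-3-fluoro-2,6-diiodophenol
Product: 3 1-bromo-2-fluoro-3,5-diiodo-4-(methoxymethoxy)benzene
Conditions: NaH (1.2 equiv), MOMCl (1.3 equiv), THF/DMF, 0 °C to rt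
Reagents that add atoms: chloromethyl methyl ether, COCCl
Why: Williamson-type O-alkylation of the acidic phenoxide with the reactive α-chloro ether should give an acetal that withstands the later palladium and organolithium chemistry.

Step 3
Reactants: 3 1-bromo-2-fluoro-3,5-diiodo-4-(methoxymethoxy)benzene
Product: 4 1-bromo-2-fluoro-4-(methoxymethoxy)-3,5-bis(3-methylbut-2-en-1-yl)benzene
Conditions: prenylSnBu3 (2.4 equiv), Pd2(dba)3 (3 mol%), AsPh3 (12 mol%), CuI (10 mol%), DMF, 50 °C
Reagents that add atoms: tributyl(3-methylbut-2-en-1-yl)stannane, CCCC[Sn](CCCC)(CCCC)CC=C(C)C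
Why: Twofold Stille coupling, in which zerovalent palladium should insert into the two C–I bonds much faster than into C–Br at this temperature and the allyl group is delivered at its unsubstituted terminus to give linear prenyl groups.

Step 4
Reactants: 5 1-(3-bromo-4-hydroxyphenyl)ethan-1-one
Product: 6 1-[3-bromo-4-(methoxymethoxy)phenyl]ethan-1-one
Conditions: K2CO3 (2 equiv), MOMCl (1.3 equiv), acetone, 0 °C to rt
Reagents that add atoms: chloromethyl methyl ether, COCCl
Why: Williamson-type O-alkylation of the phenoxide under a carbonate base too weak to enolise the methyl ketone.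

Step 5
Reactants: 6 1-[3-bromo-4-(methoxymethoxy)phenyl]ethan-1-one
Product: 7 1-[4-(methoxymethoxy)-3-(3-methylbut-2-en-1-yl)phenyl]ethan-1-one
Conditions: prenylSnBu3 (1.3 equiv), Pd(PPh3)4 (5 mol%), DMF, 90 °C
Reagents that add atoms: tributyl(3-methylbut-2-en-1-yl)stannane, CCCC[Sn](CCCC)(CCCC)CC=C(C)C
Why: Stille coupling of an aryl bromide that the para acetyl group activates for oxidative addition, run without base so that the ketone is left alone.

Step 6
Reactants: 7 1-[4-(methoxymethoxy)-3-(3-methylbut-2-en-1-yl)phenyl]ethan-1-one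
Product: 8 ethyl 3-[4-(methoxymethoxy)-3-(3-methylbut-2-en-1-yl)phenyl]-3-oxopropanoate
Conditions: NaH (2.5 equiv), (EtO)2CO (3 equiv), THF, reflux; then AcOH, 0 °C
Reagents that add atoms: diethyl carbonate, CCOC(=O)OCC
Why: Crossed Claisen condensation of the methyl ketone enolate with the non-enolisable carbonate, driven by deprotonation of the β-keto ester that forms.

Step 7
Reactants: 8 ethyl 3-[4-(methoxymethoxy)-3-(3-methylbut-2-en-1-yl)phenyl]-3-oxopropanoate
Product: 9 ethyl (3S)-3-hydroxy-3-[4-(methoxymethoxy)-3-(3-methylbut-2-en-1-yl)phenyl]propanoate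
Conditions: RuCl[(S,S)-TsDPEN](p-cymene) (1 mol%), HCO2H/Et3N (5:2), DMF, 40 °C
Reagents that add atoms: none
Why: Noyori–Ikariya asymmetric transfer hydrogenation of an aryl β-keto ester, in which the ruthenium hydride of the (S,S)-ligand delivers hydride through the aryl-oriented six-membered transition state and should thus set the (S)-carbinol, while the trisubstituted alkene and the acetal are inert to formate.

Step 8
Reactants: 9 ethyl (3S)-3-hydroxy-3-[4-(methoxymethoxy)-3-(3-methylbut-2-en-1-yl)phenyl]propanoate
Product: 10 (3S)-3-hydroxy-3-[4-(methoxymethoxy)-3-(3-methylbut-2-en-1-yl)phenyl]propanoic acid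
Conditions: LiOH·H2O (2.5 equiv), THF/H2O (3:1), 0 °C to rt; then 1 M HCl to pH 4 at 0 °C
Reagents that add atoms: lithium hydroxide, [Li+].[OH-]
Why: Saponification at low temperature, where neither retro-aldol cleavage nor dehydration of the β-hydroxy ester should compete and the carbinol center is not touched.

Step 9
Reactants: 10 (3S)-3-hydroxy-3-[4-(methoxymethoxy)-3-(3-methylbut-2-en-1-yl)phenyl]propanoic acid
Product: 11 (4S)-4-[4-(methoxymethoxy)-3-(3-methylbut-2-en-1-yl)phenyl]oxetan-2-one
Conditions: BOPCl [bis(2-oxo-1,3-oxazolidin-3-yl)phosphinic chloride] (1.5 equiv), Et3N (3 equiv), CH2Cl2, 0 °C; cold aqueous work-up, filtration through Florisil, used at once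
Reagents that add atoms: none
Why: β-Lactonisation by carboxyl activation (mixed phosphinic anhydride) and 4-exo-trig attack of the hydroxyl group, so the carbinol C–O bond is kept and the configuration is retained; the electron-rich lactone is kept cold and used directly because it can ionise at its benzylic C–O bond.

Step 10
Reactants: 4 1-bromo-2-fluoro-4-(methoxymethoxy)-3,5-bis(3-methylbut-2-en-1-yl)benzene, 11 (4S)-4-[4-(methoxymethoxy)-3-(3-methylbut-2-en-1-yl)phenyl]oxetan-2-one
Product: 14 (2S)-7-(methoxymethoxy)-2-[4-(methoxymethoxy)-3-(3-methylbut-2-en-1-yl)phenyl]-6,8-bis(3-methylbut-2-en-1-yl)-2,3-dihydro-4H-chromen-4-one, via aryllithium 12 (not isolated), via lithium aldolate 13 (not isolated)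
Conditions: 4, t-BuLi (2.0 equiv), Et2O, −78 °C, 15 min; cannulated into 11 (1.15 equiv), THF, −78 °C, 30 min; DMPU (4 equiv), −78 to 0 °C; pH 7 phosphate buffer
Reagents that add atoms: none
Why: Proposed new method: bromine–lithium exchange gives the 2-fluoroaryllithium 12, which adds to the strained lactone carbonyl of 11 with acyl–oxygen cleavage (the known opening of β-lactones by organolithiums to β-hydroxy ketones) to give the chelated lithium aldolate 13, whose alkoxide then displaces fluoride at C8a (the known intramolecular SNAr of alkoxides on 2-fluoroaryl ketones), so that C4a–C8a is in effect inserted into the acyl–oxygen bond of the four-membered ring, as an aryne inserts into an acyl–heteroatom bond. The six-membered ring C closes by a 6-endo-trig addition–elimination in which the new C4 carbonyl, ortho to C8a and lithium-chelated, takes up the charge of the Meisenheimer intermediate and LiF is expelled. No new stereocenter is formed: the C2–O1 bond is the C4–O1 bond of the lactone and is never broken, so (S)-11 should give (2S)-14 with retention. The step needs mono-addition, fixed regiochemistry of the two new bonds, and ring closure faster than retro-aldol cleavage or E1cB dehydration of the aldolate. Mono-addition is secured by inverse addition at −78 °C to a slight excess of the lactone, which is more electrophilic than the chelated aldolate ketone, and the regiochemistry by the ortho placement of lithium (from bromine) and fluorine in 12. The rate order is secured by keeping the aldolate chelated and cold, by ortho-acyl activation that the 7-O-acetal (twisted out of conjugation by its two prenyl neighbours) hardly weakens, and by the fact that the only base present is used up as LiF forms.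

Step 11
Reactants: 14 (2S)-7-(methoxymethoxy)-2-[4-(methoxymethoxy)-3-(3-methylbut-2-en-1-yl)phenyl]-6,8-bis(3-methylbut-2-en-1-yl)-2,3-dihydro-4H-chromen-4-one
Product: 15 (2S)-7-hydroxy-2-[4-hydroxy-3-(3-methylbut-2-en-1-yl)phenyl]-6,8-bis(3-methylbut-2-en-1-yl)-2,3-dihydro-4H-chromen-4-one
Conditions: conc. aq. HCl (cat.), MeOH, 40 °C
Reagents that add atoms: none
Why: Acid-catalysed transacetalisation of the two aryl methoxymethyl ethers to methanol, under which C2 of a flavanone should not epimerise (no base, no retro-oxa-Michael opening) and the prenyl groups are expected to survive at this moderate acidity and temperature.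

**Compound list**

1 | 4-bromo-3-fluorophenol | Oc1ccc(Br)c(F)c1 | starting material
2 | 4-bromo-3-fluoro-2,6-diiodophenol | Oc1c(I)cc(Br)c(F)c1I | intermediate
3 | 1-bromo-2-fluoro-3,5-diiodo-4-(methoxymethoxy)benzene | COCOc1c(I)cc(Br)c(F)c1I | intermediate
4 | 1-bromo-2-fluoro-4-(methoxymethoxy)-3,5-bis(3-methylbut-2-en-1-yl)benzene | COCOc1c(CC=C(C)C)cc(Br)c(F)c1CC=C(C)C | intermediate
5 | 1-(3-bromo-4-hydroxyphenyl)ethan-1-one | CC(=O)c1ccc(O)c(Br)c1 | starting material
6 | 1-[3-bromo-4-(methoxymethoxy)phenyl]ethan-1-one | CC(=O)c1ccc(OCOC)c(Br)c1 | intermediate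
7 | 1-[4-(methoxymethoxy)-3-(3-methylbut-2-en-1-yl)phenyl]ethan-1-one | CC(=O)c1ccc(OCOC)c(CC=C(C)C)c1 | intermediate
8 | ethyl 3-[4-(methoxymethoxy)-3-(3-methylbut-2-en-1-yl)phenyl]-3-oxopropanoate | CCOC(=O)CC(=O)c1ccc(OCOC)c(CC=C(C)C)c1 | intermediate
9 | ethyl (3S)-3-hydroxy-3-[4-(methoxymethoxy)-3-(3-methylbut-2-en-1-yl)phenyl]propanoate | CCOC(=O)C[C@H](O)c1ccc(OCOC)c(CC=C(C)C)c1 | intermediate
10 | (3S)-3-hydroxy-3-[4-(methoxymethoxy)-3-(3-methylbut-2-en-1-yl)phenyl]propanoic acid | OC(=O)C[C@H](O)c1ccc(OCOC)c(CC=C(C)C)c1 | intermediate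
11 | (4S)-4-[4-(methoxymethoxy)-3-(3-methylbut-2-en-1-yl)phenyl]oxetan-2-one | O=C1C[C@@H](c2ccc(OCOC)c(CC=C(C)C)c2)O1 | intermediate
12 | [2-fluoro-4-(methoxymethoxy)-3,5-bis(3-methylbut-2-en-1-yl)phenyl]lithium | COCOc1c(CC=C(C)C)cc([Li])c(F)c1CC=C(C)C | intermediate
13 | lithium (1S)-3-[2-fluoro-4-(methoxymethoxy)-3,5-bis(3-methylbut-2-en-1-yl)phenyl]-1-[4-(methoxymethoxy)-3-(3-methylbut-2-en-1-yl)phenyl]-3-oxopropan-1-olate | [Li+].[O-][C@@H](CC(=O)c1cc(CC=C(C)C)c(OCOC)c(CC=C(C)C)c1F)c1ccc(OCOC)c(CC=C(C)C)c1 | intermediate
14 | (2S)-7-(methoxymethoxy)-2-[4-(methoxymethoxy)-3-(3-methylbut-2-en-1-yl)phenyl]-6,8-bis(3-methylbut-2-en-1-yl)-2,3-dihydro-4H-chromen-4-one | CC(C)=CCc1cc([C@@H]2CC(=O)c3cc(CC=C(C)C)c(OCOC)c(CC=C(C)C)c3O2)ccc1OCOC | intermediate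
15 | (2S)-7-hydroxy-2-[4-hydroxy-3-(3-methylbut-2-en-1-yl)phenyl]-6,8-bis(3-methylbut-2-en-1-yl)-2,3-dihydro-4H-chromen-4-one | CC(C)=CCc1cc([C@@H]2CC(=O)c3cc(CC=C(C)C)c(O)c(CC=C(C)C)c3O2)ccc1O | target

**Step count and risks**

Total step count: 11. Longest linear sequence: 8 steps (from 5 to 15, steps 4 to 11).

Step 10 (proposed new method). Three processes may defeat it. The aryllithium may add a second time, to the ketone released on ring opening. The aryllithium may lose LiF before it meets the lactone. The lithium aldolate may undergo retro-aldol cleavage or E1cB dehydration before substitution at C8a, with loss of material or of configuration. The fallback uses known reactions, sets out from 11 (with 4) and returns at 14. The lactone would be opened at the acyl carbon with the chloromagnesium amide made from MeNH(OMe)·HCl and iPrMgCl (THF, −20 °C) to give the hydroxy Weinreb amide F1. Silylation (Et3SiCl, imidazole, DMF) would give the triethylsilyl ether F2. Addition of aryllithium 12, made from 4 as in step 10, at −78 °C would give after work-up the β-silyloxy 2-fluoroaryl ketone F3; over-addition is blocked by the chelated tetrahedral intermediate. Anhydrous CsF in DMF (0 °C to rt) would then remove the silyl group, and the oxygen set free would close ring C by intramolecular SNAr to 14. Ring C still comes from the lactone ring, but acylation and closure are separated and no lithium aldolate has to be warmed.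

Step 3. Three processes may intrude: oxidative addition at C–Br once the iodides are consumed, slow coupling at the iodine flanked by fluorine and the acetal, and allyl transfer with transposition to 1,1-dimethylallyl groups. The fallback reverses the polarity, sets out from 3 and returns at 4. Iodine–magnesium exchange with iPrMgCl·LiCl (THF, −40 °C) is expected first at the iodine between fluorine and the acetal oxygen and would give the arylmagnesium chloride F4. Alkylation with 1-bromo-3-methylbut-2-ene at its primary carbon under CuBr·SMe2 catalysis would give the monoprenylated iodide F5. A second exchange at −20 °C would give the arylmagnesium chloride F6, and the same alkylation leads to 4. The C–Br bond is not exchanged at these temperatures.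

Step 11. The freed phenols may add under acid catalysis to the neighbouring prenyl double bonds (closure to chromans), and the hindered 7-O-acetal may cleave slowly. The fallback avoids protic acid, sets out from 14 and returns at 15. Et3SiOTf with 2,2'-bipyridyl (MeCN, 0 °C) would exchange both aryl methoxymethyl groups for silyl groups to give the bis(triethylsilyl) ether F7. HF·pyridine in THF/pyridine (0 °C) would then cleave the aryl silyl ethers to 15 without base, so C2 is not endangered.

Further compounds
F1 | step 10 | (3S)-3-hydroxy-N-methoxy-N-methyl-3-[4-(methoxymethoxy)-3-(3-methylbut-2-en-1-yl)phenyl]propanamide | CON(C)C(=O)C[C@H](O)c1ccc(OCOC)c(CC=C(C)C)c1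
F2 | step 10 | (3S)-N-methoxy-N-methyl-3-[4-(methoxymethoxy)-3-(3-methylbut-2-en-1-yl)phenyl]-3-[(triethylsilyl)oxy]propanamide | CON(C)C(=O)C[C@H](O[Si](CC)(CC)CC)c1ccc(OCOC)c(CC=C(C)C)c1
F3 | step 10 | (3S)-1-[2-fluoro-4-(methoxymethoxy)-3,5-bis(3-methylbut-2-en-1-yl)phenyl]-3-[4-(methoxymethoxy)-3-(3-methylbut-2-en-1-yl)phenyl]-3-[(triethylsilyl)oxy]propan-1-one | CC[Si](CC)(CC)O[C@@H](CC(=O)c1cc(CC=C(C)C)c(OCOC)c(CC=C(C)C)c1F)c1ccc(OCOC)c(CC=C(C)C)c1
F4 | step 3 | [3-bromo-2-fluoro-5-iodo-6-(methoxymethoxy)phenyl]magnesium chloride | COCOc1c(I)cc(Br)c(F)c1[Mg]Cl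
F5 | step 3 | 1-bromo-2-fluoro-5-iodo-4-(methoxymethoxy)-3-(3-methylbut-2-en-1-yl)benzene | COCOc1c(I)cc(Br)c(F)c1CC=C(C)C
F6 | step 3 | [5-bromo-4-fluoro-2-(methoxymethoxy)-3-(3-methylbut-2-en-1-yl)phenyl]magnesium chloride | COCOc1c([Mg]Cl)cc(Br)c(F)c1CC=C(C)C
F7 | step 11 | (2S)-7-[(triethylsilyl)oxy]-2-{3-(3-methylbut-2-en-1-yl)-4-[(triethylsilyl)oxy]phenyl}-6,8-bis(3-methylbut-2-en-1-yl)-2,3-dihydro-4H-chromen-4-one | CC(C)=CCc1cc([C@@H]2CC(=O)c3cc(CC=C(C)C)c(O[Si](CC)(CC)CC)c(CC=C(C)C)c3O2)ccc1O[Si](CC)(CC)CC
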